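Retrosynthetic overview
1. Locants, kept for every intermediate: C1 CHOAc beside C10, C2 CH2, C3 fusion CH, C4 CHMe, C5 CHOAc, C6 CH2, C7=C11(C12H3)(C13H2O), C8 bis-allylic fusion CH, C9=C10(Me). Ring A is C1-C2-C3-C8-C9-C10 and ring B is C3-C4-C5-C6-C7-C8.
2. Feature used: the oxygen on C5, the ring A alkene C9=C10 next to C8, and the alkylidene C7=C11 on ring B are what an allenyl oxy-Cope shift leaves behind. Cutting C7-C8 and redrawing a C5-C10 bond leads back to a 2-allenylbicyclo[2.2.2]oct-5-en-2-ol.
3. Ring A is made first, inside the bicycle (Wessely oxidation of 2,6-dimethylphenol, then a Diels-Alder reaction with an enol ether). Ring B is closed last by the [3,3] shift, which also sets C8 and turns the allene axis into the E geometry of C7=C11.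
4. The axis comes from C11 of an alkynyl oxirane: asymmetric epoxidation of methallyl alcohol, Corey-Fuchs homologation, addition to the C5 ketone, syn SN2' hydride opening. The bicycle is resolved with a lipase, and neopentyl C1 is inverted by oxidation and face-selective reduction, not by substitution.
5. After the shift: axial hydride attack at C5, desilylation, formylation of primary O13, acetylation of O1 and O5.

Key step: step 13

Remark: endo means that the C1 oxygen points to the C8=C9 bridge and exo that it points to the C4-C5 bridge; i-Bu2AlH is assumed to open the alkynyl oxirane in the syn SN2' sense, which dictates the D-(−)-tartrate in step 8.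

Step 1
Reactants: 1 2,6-dimethylphenol
Product: 2 rac-6-acetoxy-2,6-dimethylcyclohexa-2,4-dien-1-one
Conditions: Pb(OAc)4, AcOH, rt
Reagents that add atoms: lead tetraacetate, CC(=O)O[Pb](OC(C)=O)(OC(C)=O)OC(C)=O
Why: Wessely oxidation, in which the aryloxy-lead intermediate delivers acetate to a methyl-bearing ortho carbon and should give the racemic ortho-quinol acetate, whose 2,6-disubstitution slows self-dimerisation.

Step 2
Reactants: 2 rac-6-acetoxy-2,6-dimethylcyclohexa-2,4-dien-1-one; 3 trimethyl(vinyloxy)silane
Product: 5 rac-endo hydroxy acetoxy ketone (bicyclo[2.2.2]octenone; C1-OH endo; C4-OAc towards the C1-C2 bridge), via silyl ether cycloadduct 4 (not isolated)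
Conditions: 3 (excess), toluene, sealed tube, 100 °C; then citric acid, MeOH, rt
Reagents that add atoms: none
Why: Inverse-electron-demand Diels-Alder reaction of the electron-poor dienone with an enol ether, in which the nucleophilic CH2 terminus (C2) bonds to the dienone terminus C3 and the oxygen-bearing C1 to C10, the silyloxy group lies endo and the dienophile enters on the acetoxy face of C4, after which mild methanolysis removes only the trimethylsilyl group.

Step 3
Reactants: 5 rac-endo hydroxy acetoxy ketone
Product: 6 (1S)-endo hydroxy acetoxy ketone (single enantiomer; recovered alcohol)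
Conditions: Burkholderia cepacia lipase (immobilised), vinyl acetate, t-BuOMe, 35 °C, stopped just past half conversion; chromatography
Reagents that add atoms: none
Why: Lipase-catalysed kinetic resolution by irreversible transesterification, in which the empirical large/medium size rule (C10 large, C2 medium) predicts faster acylation of the (1R) alcohol, so the wanted (1S) alcohol should stay unreacted and be separated from the acetate.

Step 4
Reactants: 6 (1S)-endo hydroxy acetoxy ketone
Product: 7 bicyclic 1,5-dione (C1=O and C5=O on quaternary C10)
Conditions: Dess-Martin periodinane, CH2Cl2, rt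
Reagents that add atoms: none
Why: Dess-Martin oxidation of the only free alcohol under neutral conditions, chosen because C1 is neopentyl (next to quaternary C10) and closed to SN2 inversion, so its configuration is erased here and reset in the next step.

Step 5
Reactants: 7 bicyclic 1,5-dione
Product: 8 (1R)-exo hydroxy acetoxy ketone
Conditions: LiAlH(O-t-Bu)3, THF, −40 → 0 °C; aq potassium sodium tartrate
Reagents that add atoms: none
Why: Chemo- and diastereoselective hydride reduction, in which C5=O lies between two quaternary carbons and stays, while at C1=O the cleft towards the C4-C5 bridge is closed by the C4 acetoxy group, so the bulky hydride should come from the side of the flat C8=C9 bridge and push the new hydroxyl (1R) towards the C4-C5 bridge.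

Step 6
Reactants: 8 (1R)-exo hydroxy acetoxy ketone
Product: 9 exo tert-butyldimethylsilyl ether of the acetoxy ketone
Conditions: TBSOTf, 2,6-lutidine, CH2Cl2, 0 °C
Reagents that add atoms: tert-butyldimethylsilyl triflate, CC(C)(C)[Si](C)(C)OS(=O)(=O)C(F)(F)F
Why: Silylation of a hindered secondary alcohol with a silyl triflate, done at this stage because the ketone has no alpha hydrogen and cannot form a silyl enol ether.

Step 7
Reactants: 9 exo silyl ether of the acetoxy ketone
Product: 11 bicyclic ketone (4R; C4-Me towards the C8=C9 bridge; C1-OTBS exo), via C4-epimeric ketone 10 (not isolated)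
Conditions: SmI2, THF-MeOH, −78 °C; crude product then DBU (cat.), CH2Cl2, rt
Reagents that add atoms: none
Why: SmI2 reduction of an alpha-acetoxy ketone (two single-electron transfers, loss of acetate, protonation of the samarium enolate) followed by base equilibration at C4, the only enolisable position, which should place the methyl group on the less crowded side facing the C8=C9 bridge, with no beta-elimination possible because C10 is quaternary.

Step 8
Reactants: 12 methallyl alcohol
Product: 13 (R)-2-methylglycidol
Conditions: Ti(O-i-Pr)4 (cat.), D-(−)-diisopropyl tartrate (cat.), PhCMe2OOH, 4 Å MS, CH2Cl2, −20 °C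
Reagents that add atoms: cumene hydroperoxide, CC(C)(OO)c1ccccc1
Why: Katsuki-Sharpless asymmetric epoxidation, in which the D-(−)-tartrate titanium complex should give the (R)-epoxy alcohol (the L-(+)-tartrate gives the S series) and so sets C11.

Step 9
Reactants: 13 (R)-2-methylglycidol
Product: 14 (S)-2-methyloxirane-2-carbaldehyde
Conditions: Dess-Martin periodinane, CH2Cl2, 0 °C → rt; filtered, kept as a CH2Cl2 solution (volatile)
Reagents that add atoms: none
Why: Dess-Martin oxidation of a primary alcohol, in which quaternary C11 cannot epimerise and the descriptor changes only through the priority rules.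

Step 10
Reactants: 14 (S)-2-methyloxirane-2-carbaldehyde
Product: 15 (R)-2-(2,2-dibromoethenyl)-2-methyloxirane
Conditions: CBr4, PPh3, Et3N, CH2Cl2, −60 → 0 °C
Reagents that add atoms: carbon tetrabromide, BrC(Br)(Br)Br
Why: Ramirez olefination (first Corey-Fuchs stage) with Ph3P=CBr2, buffered with Et3N so that the oxirane is not opened, which gives a non-volatile store of the C6-C7 alkyne.

Step 11
Reactants: 15 (R)-2-(2,2-dibromoethenyl)-2-methyloxirane; 11 bicyclic ketone
Product: 17 alkynyl oxirane carbinol (C5-OH towards C1; alkynyl group over the C8=C9 bridge), via lithium acetylide 16 (not isolated)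
Conditions: n-BuLi (2 equiv per 15), THF, −78 °C; then 11, −78 → 0 °C; aq NH4Cl
Reagents that add atoms: none
Why: The second Corey-Fuchs stage (Br/Li exchange, 1,2-shift, deprotonation) gives the slim lithium acetylide, whose 1,2-addition should take place from the side of the C8=C9 bridge because the other carbonyl face is covered by the exo C1 silyloxy group, which sets C5.

Step 12
Reactants: 17 alkynyl oxirane carbinol
Product: 18 (aR)-allenyl bicyclo[2.2.2]octenol (C5-OH and C13-OH free; C1-OTBS)
Conditions: i-Bu2AlH (excess), CH2Cl2, −78 → 0 °C; aq potassium sodium tartrate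
Reagents that add atoms: none
Why: SN2' reduction of an alkynyl oxirane, in which aluminium bound to the oxirane oxygen delivers hydride to C6 on the side of the breaking C11-O bond (syn), so the (R) centre C11 should be translated into the (aR) axis C6=C7=C11 while O13 is released as the primary alcohol.

Step 13
Reactants: 18 (aR)-allenyl bicyclo[2.2.2]octenol
Product: 21 cis-decalin C5 ketone (8S; E alkene C7=C11; C13-OH free), via dipotassium dialkoxide 19 (not isolated), via dipotassium dienolate alkoxide 20 (not isolated)
Conditions: KH (excess), 18-crown-6, THF, 0 °C → rt; cannulated into AcOH-THF, −78 °C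
Reagents that add atoms: none
Why: KH removes both hydroxyl protons, and in dialkoxide 19 the C5 oxyanion weakens the C5-C10 bond so that the C6=C7 pi bond of the allene, the C5-C10 sigma bond and the C8=C9 pi bond trade places in one concerted suprafacial [3,3] shift, an anionic oxy-Cope rearrangement as known for 2-alkenyl- and 2-allenylbicyclo[2.2.2]oct-5-en-2-ols (reading an alkene geometry out of a fully substituted allene terminus goes one step beyond those cases). Ring B (C3-C4-C5-C6-C7-C8) closes through the new C7-C8 bond in a boat-like six-centre transition state, while loss of the C5-C10 bond leaves ring A as a cyclohexene with the C9=C10 alkene, and relief of cage strain together with dienolate formation makes the step irreversible. The one new stereocentre C8 is fixed by the cage: C7 hangs over the face of C8=C9 that looks at the C4-C5 bridge, so H8 ends cis to H3 (8S, cis-decalin). The distal allene pi bond is a spectator that becomes C7=C11, only the rotamer about C5-C6 that holds C7 above C8 can react, and in it the (aR) axis turns methyl C12 towards C8 and C13 away from it, which gives the E alkene; face selectivity at the allene and at C8 is thus secured by the rigid bicycle and not by a reagent. O13 travels as a potassium alkoxide because a silyloxy or alkoxy group at C13 would be expelled from the dienolate by vinylogous beta-elimination, and a reversible silyl shift from O1 to O5 is harmless since only the C5 alkoxide rearranges. Inverse quench into cold AcOH protonates dienolate 20 at the alpha carbon C6, which keeps C7=C11 out of conjugation and leaves C4 untouched.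

Step 14
Reactants: 21 cis-decalin C5 ketone
Product: 22 (5R)-diol (C5-OH equatorial; C13-OH; C1-OTBS)
Conditions: NaBH4, CeCl3·7H2O, MeOH, −78 °C
Reagents that add atoms: none
Why: Luche-type 1,2-reduction in a non-basic medium so that the beta,gamma-alkene does not move, where allylic strain with C12 holds ring B in the chair with C9 axial, H8 equatorial and C4-Me equatorial, and hydride should attack C5 axially on the face of H3 to give the equatorial (5R) alcohol trans to the C4 methyl.

Step 15
Reactants: 22 (5R)-diol
Product: 23 triol (O1, O5 and O13 free)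
Conditions: TBAF, THF, rt
Reagents that add atoms: none
Why: Fluoride cleavage of the single silyl ether, which touches no stereocentre and finds no base-sensitive group now that the ketone is reduced.

Step 16
Reactants: 23 triol
Product: 24 C13 formate diol
Conditions: HCO2CH2CF3 (slight excess), THF, 45 °C
Reagents that add atoms: 2,2,2-trifluoroethyl formate, O=COCC(F)(F)F
Why: Chemoselective O-formylation by transesterification with an activated formate, in which the primary allylic O13 should react much faster than the secondary O1 and O5.

Step 17
Reactants: 24 C13 formate diol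
Product: 25 CNP0262962.1 (target)
Conditions: Ac2O, pyridine, DMAP (cat.), CH2Cl2, 0 °C → rt
Reagents that add atoms: acetic anhydride, CC(=O)OC(C)=O
Why: DMAP-catalysed acetylation of both secondary alcohols with retention at C1 and C5, under anhydrous mild conditions that leave the formate in place.

Compound list
1 | 2,6-dimethylphenol | Cc1cccc(C)c1O | starting material
2 | rac-6-acetoxy-2,6-dimethylcyclohexa-2,4-dien-1-one | CC(=O)OC1(C)C=CC=C(C)C1=O | intermediate
3 | trimethyl(vinyloxy)silane | C=CO[Si](C)(C)C | starting material
4 | silyl ether cycloadduct (racemate, relative configuration drawn): bicyclo[2.2.2]octenone with bridgeheads C10(Me) and C3(H), C1-OSiMe3 endo, C4-OAc towards the C1-C2 bridge | C[Si](C)(C)O[C@H]1C[C@@H]2[C@](C)(OC(C)=O)C(=O)[C@@]1(C)C=C2 | intermediate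
5 | rac-endo hydroxy acetoxy ketone (racemate, relative configuration drawn) | O[C@H]1C[C@@H]2[C@](C)(OC(C)=O)C(=O)[C@@]1(C)C=C2 | intermediate
6 | (1S)-endo hydroxy acetoxy ketone, single enantiomer | O[C@H]1C[C@@H]2[C@](C)(OC(C)=O)C(=O)[C@@]1(C)C=C2 | intermediate
7 | bicyclic 1,5-dione (C1=O, C5=O, C4 acetoxy) | O=C1C[C@@H]2[C@](C)(OC(C)=O)C(=O)[C@@]1(C)C=C2 | intermediate
8 | (1R)-exo hydroxy acetoxy ketone | O[C@@H]1C[C@@H]2[C@](C)(OC(C)=O)C(=O)[C@@]1(C)C=C2 | intermediate
9 | exo tert-butyldimethylsilyl ether of the acetoxy ketone | CC(C)(C)[Si](C)(C)O[C@@H]1C[C@@H]2[C@](C)(OC(C)=O)C(=O)[C@@]1(C)C=C2 | intermediate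
10 | C4-epimeric ketone (C4-Me towards the C1-C2 bridge) | CC(C)(C)[Si](C)(C)O[C@@H]1C[C@@H]2[C@H](C)C(=O)[C@@]1(C)C=C2 | intermediate
11 | bicyclic ketone (4R, C4-Me towards the C8=C9 bridge, C1-OTBS exo) | CC(C)(C)[Si](C)(C)O[C@@H]1C[C@@H]2[C@@H](C)C(=O)[C@@]1(C)C=C2 | intermediate
12 | methallyl alcohol | C=C(C)CO | starting material
13 | (R)-2-methylglycidol | C[C@@]1(CO)CO1 | intermediate
14 | (S)-2-methyloxirane-2-carbaldehyde | C[C@@]1(C=O)CO1 | intermediate
15 | (R)-2-(2,2-dibromoethenyl)-2-methyloxirane | C[C@@]1(C=C(Br)Br)CO1 | intermediate
16 | lithium acetylide of (R)-2-ethynyl-2-methyloxirane | C[C@@]1(C#C[Li])CO1 | intermediate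
17 | alkynyl oxirane carbinol (C5-OH towards C1, alkynyl over C8=C9, C11 R) | CC(C)(C)[Si](C)(C)O[C@@H]1C[C@@H]2[C@@H](C)[C@@](O)(C#C[C@]3(C)CO3)[C@@]1(C)C=C2 | intermediate
18 | (aR)-allenyl bicyclo[2.2.2]octenol, precursor of the key step | CC(C)(C)[Si](C)(C)O[C@@H]1C[C@@H]2[C@@H](C)[C@@](O)(C([H])=[C@]=C(C)CO)[C@@]1(C)C=C2 | intermediate
19 | dipotassium dialkoxide of 18 | CC(C)(C)[Si](C)(C)O[C@@H]1C[C@@H]2[C@@H](C)[C@@]([O-])(C([H])=[C@]=C(C)C[O-])[C@@]1(C)C=C2.[K+].[K+] | intermediate
20 | dipotassium dienolate alkoxide (C5=C6 enolate, C7=C11 alkene, O13 alkoxide) | CC(C)(C)[Si](C)(C)O[C@@H]1C[C@@H]2[C@@H](C)C([O-])=C/C(=C(/C)C[O-])[C@@H]2C=C1C.[K+].[K+] | intermediate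
21 | cis-decalin C5 ketone, product of the key step (1R,3S,4R,8S; E alkene) | CC(C)(C)[Si](C)(C)O[C@@H]1C[C@@H]2[C@@H](C)C(=O)C/C(=C(/C)CO)[C@@H]2C=C1C | intermediate
22 | (5R)-diol | CC(C)(C)[Si](C)(C)O[C@@H]1C[C@@H]2[C@@H](C)[C@H](O)C/C(=C(/C)CO)[C@@H]2C=C1C | intermediate
23 | triol | O[C@@H]1C[C@@H]2[C@@H](C)[C@H](O)C/C(=C(/C)CO)[C@@H]2C=C1C | intermediate
24 | C13 formate diol | O[C@@H]1C[C@@H]2[C@@H](C)[C@H](O)C/C(=C(/C)COC=O)[C@@H]2C=C1C | intermediate
25 | CNP0262962.1 (1R,3S,4R,5R,8S; E alkene C7=C11) | CC(=O)O[C@@H]1C[C@@H]2[C@@H](C)[C@H](OC(C)=O)C/C(=C(/C)COC=O)[C@@H]2C=C1C | target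

Total step count: 17. Longest linear sequence: 14 (steps 1-7 and 11-17).

Steps most likely to fail

Step 13. The alkene geometry may erode through rotation about the C7-C11 bond in the delocalised dienolate. The shift may also be slowed by crowding or temporary silylation at O5, and protonation at the gamma carbon on quench would move the alkene into conjugation. The fallback replaces the anionic shift by a neutral siloxy-Cope rearrangement, so that no free dienolate exists. It sets out from 18. Both hydroxyls are silylated (TMSOTf, 2,6-lutidine, CH2Cl2, −78 °C) to give the bis(trimethylsilyl) ether F1. This is heated in o-dichlorobenzene in a sealed tube at about 180 °C with a little N,O-bis(trimethylsilyl)acetamide as proton scavenger. The same concerted axis-to-geometry transfer should give the silyl dienol ether F2. Cold methanolysis (citric acid, MeOH, 0 °C) frees O13 and protonates C6, and the route is rejoined at 21.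

Step 12. Hydride delivery may be only partly syn, which would lower or reverse the centre-to-axis transfer. The oxirane may instead be opened directly at C13, or the C5 alkoxide may direct a hydroalumination of the alkyne. The fallback uses an opening whose anti sense is established, applied to the C11 epimer. It sets out from 12 and 11. Epoxidation of 12 with L-(+)-diisopropyl tartrate gives (S)-2-methylglycidol F3. Oxidation as in step 9 gives (R)-2-methyloxirane-2-carbaldehyde F4, and olefination as in step 10 gives (S)-2-(2,2-dibromoethenyl)-2-methyloxirane F5. n-BuLi converts this into the enantiomeric lithium acetylide F6, which adds to 11 to give the C11-epimeric alkynyl oxirane carbinol F7. A copper hydride catalysed SN2' reduction follows ((IPr)CuCl with IPr = 1,3-bis(2,6-diisopropylphenyl)imidazol-2-ylidene, NaO-t-Bu, polymethylhydrosiloxane, toluene, 0 °C → rt, then K2CO3, MeOH). Anti delivery of hydride should produce the same (aR) axis, and the route is rejoined at 18.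

Step 3. The cage alcohol next to quaternary C10 may be too hindered for acyl transfer in the enzyme, or both enantiomers may be acylated at similar rates. The fallback is a classical resolution through covalent diastereomers. It sets out from 5, which is heated with (R)-1-(1-naphthyl)ethyl isocyanate and DMAP in toluene. This gives the carbamate of the (1S) alcohol F8 and the carbamate of the (1R) alcohol F9, which are separated by chromatography or crystallisation. Non-hydrolytic cleavage of F8 with HSiCl3 and Et3N in CH2Cl2 leaves the tertiary acetate in place, and the route is rejoined at 6.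

Further compounds
F1 | step 13 | bis(trimethylsilyl) ether of 18 (O5 and O13 silylated) | CC(C)(C)[Si](C)(C)O[C@@H]1C[C@@H]2[C@@H](C)[C@@](O[Si](C)(C)C)(C([H])=[C@]=C(C)CO[Si](C)(C)C)[C@@]1(C)C=C2
F2 | step 13 | silyl dienol ether of the cis-decalin (C5-OSiMe3, C5=C6, Z alkene C7=C11, C13-OSiMe3) | CC(C)(C)[Si](C)(C)O[C@@H]1C[C@@H]2[C@@H](C)C(O[Si](C)(C)C)=C/C(=C(/C)CO[Si](C)(C)C)[C@@H]2C=C1C
F3 | step 12 | (S)-2-methylglycidol | C[C@]1(CO)CO1
F4 | step 12 | (R)-2-methyloxirane-2-carbaldehyde | C[C@]1(C=O)CO1
F5 | step 12 | (S)-2-(2,2-dibromoethenyl)-2-methyloxirane | C[C@]1(C=C(Br)Br)CO1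
F6 | step 12 | lithium acetylide of (S)-2-ethynyl-2-methyloxirane | C[C@]1(C#C[Li])CO1
F7 | step 12 | C11-epimeric alkynyl oxirane carbinol | CC(C)(C)[Si](C)(C)O[C@@H]1C[C@@H]2[C@@H](C)[C@@](O)(C#C[C@@]3(C)CO3)[C@@]1(C)C=C2
F8 | step 3 | (R)-1-(1-naphthyl)ethyl carbamate of the (1S) alcohol | C[C@@H](NC(=O)O[C@H]1C[C@@H]2[C@](C)(OC(C)=O)C(=O)[C@@]1(C)C=C2)c1cccc2ccccc12
F9 | step 3 | (R)-1-(1-naphthyl)ethyl carbamate of the (1R) alcohol | C[C@@H](NC(=O)O[C@@H]1C[C@H]2[C@@](C)(OC(C)=O)C(=O)[C@]1(C)C=C2)c1cccc2ccccc12
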